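**Plan**

- Numbering: on each guaiacyl ring C1 carries the C7–C8–C9 propanoic acid, C3 the methoxy group and C4 the hydroxyl group; C5–C5' is the biaryl bond.
- Feature: each arm is an aryl–C7H2–C8H2–C9O2H unit para to the C4 phenol, a hydrogenated cinnamic acid. C7 can therefore come from an aldehyde carbon and C8–C9 from malonic acid, and the symmetry about C5–C5' lets both arms be built in one operation.
- Retrosynthesis: the two C7–C8 single bonds go back to C7=C8 alkenes, both alkenes are cut to a biaryl dialdehyde plus two malonic acids, and the C5–C5' bond is cut to two vanillin molecules.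
- Forward: the biaryl bond is made first by oxidative phenol coupling, both two-carbon units are then attached to the formyl groups in one pot, and both alkenes are finally saturated. No ring is formed and no protecting group is used.
- Stereochemistry: the target has no stereocentre and the 2,2'-biphenol axis is not configurationally stable. The E alkenes of the intermediate diacid are removed by the hydrogenation.

Key step: step 2

**Route**

Step 1
Reactants: 1 vanillin (two molecules)
Product: 2 dehydrodivanillin (6,6'-dihydroxy-5,5'-dimethoxybiphenyl-3,3'-dicarbaldehyde)
Conditions: FeSO4·7H2O (cat.), Na2S2O8 (0.55 equiv), H2O, 50–60 °C; the solid is collected, dissolved in aq NaOH and reprecipitated with HCl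
Reagents that add atoms: none
Why: In this oxidative phenol coupling, divalent iron cleaves persulfate to the sulfate radical anion, which oxidises vanillin to a phenoxyl radical whose only open ortho or para position is C5 (C1 carries the formyl group, C3 the methoxy group), so C5–C5' dimerisation and rearomatisation should give the biphenol, which precipitates from water and is thereby withdrawn from further oxidation.

Step 2
Reactants: 2 dehydrodivanillin; 3 malonic acid (5 equiv)
Product: 5 (E,E)-5,5'-dehydrodiferulic acid, via bis(benzylidenemalonic acid) 4 (not isolated)
Conditions: piperidine (0.3 equiv), pyridine, 80 °C; then cold aq HCl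
Reagents that add atoms: malonic acid (3), OC(=O)CC(=O)O
Why: This is the Knoevenagel condensation in its Doebner modification, the reaction that converts vanillin into ferulic acid, applied to both formyl groups of 2. Piperidine turns each C7 aldehyde into an iminium ion, the malonate enolate adds to it to form the C7–C8 bond, and loss of piperidine gives the arylidenemalonic acid 4, which decarboxylates in hot pyridine to the conjugated acid. No ring is closed and no stereocentre is created; the E geometry of each C7=C8 bond follows from the thermodynamic preference in the decarboxylation and is removed in step 3. The step needs complete reaction of both aldehydes and no second decarboxylation to vinylphenols: the two formyl groups are equivalent and sit on different rings, so the first condensation should not slow the second, iminium activation offsets the electron donation of the para-phenoxide, and excess malonic acid with a bath temperature near 80 °C and substoichiometric piperidine should hold the reaction at the cinnamic acid stage. Acidification should precipitate the diacid and remove pyridine and piperidine as their hydrochlorides before the hydrogenation.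

Step 3
Reactants: 5 (E,E)-5,5'-dehydrodiferulic acid
Product: 6 3,3'-(6,6'-dihydroxy-5,5'-dimethoxybiphenyl-3,3'-diyl)dipropanoic acid (target, CNP0122720.0)
Conditions: H2 (1 atm), 10% Pd/C, MeOH–THF, rt
Reagents that add atoms: none
Why: Heterogeneous catalytic hydrogenation on palladium should saturate the two conjugated disubstituted C7=C8 alkenes at ambient pressure, while the arenes, aryl methyl ethers, phenols and carboxylic acids are inert under these conditions and no stereocentre arises.

**Compound list**

1 | vanillin (4-hydroxy-3-methoxybenzaldehyde) | COc1cc(C=O)ccc1O | starting material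
2 | dehydrodivanillin (6,6'-dihydroxy-5,5'-dimethoxybiphenyl-3,3'-dicarbaldehyde) | COc1cc(C=O)cc(-c2cc(C=O)cc(OC)c2O)c1O | intermediate
3 | malonic acid | OC(=O)CC(=O)O | starting material
4 | bis(benzylidenemalonic acid): 2,2'-[(6,6'-dihydroxy-5,5'-dimethoxybiphenyl-3,3'-diyl)dimethanylylidene]dimalonic acid | COc1cc(C=C(C(=O)O)C(=O)O)cc(-c2cc(C=C(C(=O)O)C(=O)O)cc(OC)c2O)c1O | intermediate
5 | (E,E)-5,5'-dehydrodiferulic acid: (2E,2'E)-3,3'-(6,6'-dihydroxy-5,5'-dimethoxybiphenyl-3,3'-diyl)bis(prop-2-enoic acid) | COc1cc(/C=C/C(=O)O)cc(-c2cc(/C=C/C(=O)O)cc(OC)c2O)c1O | intermediate
6 | 3,3'-(6,6'-dihydroxy-5,5'-dimethoxybiphenyl-3,3'-diyl)dipropanoic acid | COc1cc(CCC(=O)O)cc(-c2cc(CCC(=O)O)cc(OC)c2O)c1O | target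

**Step count**

Total steps: 3. Longest linear sequence: 3 steps (1 → 2 → 5 → 6).

**Steps most likely to fail**

Step 2. Dehydrodivanillin is poorly soluble and its para-phenoxide form is a weak electrophile, so the second formyl group may condense incompletely. Prolonged heating with amine may also decarboxylate the cinnamic acid further to a vinylphenol. The fallback sets out from 2 and forms the same C7=C8 bonds by Wittig olefination with the stabilised ylide Ph3P=CHCO2Et (3 equiv) in DMF at 80 °C, a reaction that tolerates free para-hydroxybenzaldehydes. This should give diethyl (E,E)-5,5'-dehydrodiferulate F1. Saponification with aq NaOH in THF under nitrogen, followed by acidification, returns to the route at 5.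

Step 1. The oxidation may not stop at the dimer and may lead on to oligomers and quinoid material, and the insoluble product is hard to free from them. The fallback sets out from 1 and fixes the coupling site with a halogen:
- Iodination with I2 and NaHCO3 in water should give 5-iodovanillin F2.
- Benzylation with BnBr and K2CO3 in DMF should give 4-(benzyloxy)-3-iodo-5-methoxybenzaldehyde F3.
- Ullmann homocoupling with activated Cu powder in DMF at 150 °C should give 6,6'-bis(benzyloxy)-5,5'-dimethoxybiphenyl-3,3'-dicarbaldehyde F4.
- Debenzylation with BCl3 and pentamethylbenzene in CH2Cl2 at −78 °C, which leaves the aldehydes and methyl ethers untouched, returns to the route at 2.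

Step 3. The diacid dissolves poorly and traces of pyridine or piperidine can poison the catalyst, so saturation of the second alkene may stall. The fallback sets out from 5 and moves the reduction to the ester stage:
- Fischer esterification (MeOH, cat. H2SO4, reflux) should give dimethyl (E,E)-5,5'-dehydrodiferulate F5, which is soluble and can be purified by chromatography.
- Hydrogenation (H2, Pd/C, EtOAc–MeOH) should give dimethyl 3,3'-(6,6'-dihydroxy-5,5'-dimethoxybiphenyl-3,3'-diyl)dipropanoate F6.
- Saponification with LiOH in degassed THF–water, followed by acidification, returns to the route at 6.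

**Further compounds**

F1 | step 2 | diethyl (E,E)-5,5'-dehydrodiferulate | CCOC(=O)/C=C/c1cc(OC)c(O)c(-c2cc(/C=C/C(=O)OCC)cc(OC)c2O)c1
F2 | step 1 | 5-iodovanillin (4-hydroxy-3-iodo-5-methoxybenzaldehyde) | COc1cc(C=O)cc(I)c1O
F3 | step 1 | 4-(benzyloxy)-3-iodo-5-methoxybenzaldehyde | COc1cc(C=O)cc(I)c1OCc1ccccc1
F4 | step 1 | 6,6'-bis(benzyloxy)-5,5'-dimethoxybiphenyl-3,3'-dicarbaldehyde | COc1cc(C=O)cc(-c2cc(C=O)cc(OC)c2OCc2ccccc2)c1OCc1ccccc1
F5 | step 3 | dimethyl (E,E)-5,5'-dehydrodiferulate | COC(=O)/C=C/c1cc(OC)c(O)c(-c2cc(/C=C/C(=O)OC)cc(OC)c2O)c1
F6 | step 3 | dimethyl 3,3'-(6,6'-dihydroxy-5,5'-dimethoxybiphenyl-3,3'-diyl)dipropanoate | COC(=O)CCc1cc(OC)c(O)c(-c2cc(CCC(=O)OC)cc(OC)c2O)c1
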